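**Assumption:** pent-4-ynal is taken as a stock aldehyde, and the (2R,5R) antipode of 2,5-diphenylpyrrolidine is taken to give the 2S chloride (if the sense is the reverse, the (2S,5S) catalyst is used). The target as drawn has the two side chains trans across the ring oxygen and each halogen trans to its neighbouring side chain.

## Retrosynthetic overview

1. Target ⇐ silyl-protected (Z)-enyne ⇐ aldehyde 14 (Peterson olefination) ⇐ ester 12.
2. (E)-Bromopentenyl group of 12 ⇐ (Z)-alkenyl boronate 11 (bromodeboronation with retention) ⇐ cross-metathesis of the allyl group of 8.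
3. Key step: 8 ⇐ dihydropyran 6 + allyl bromide by a bromine-atom chain that forms C–Br and C–allyl trans-diaxially; this sets both remaining ring stereocentres and the trans relationship of the two side chains.
4. The only ring (dihydropyran 6) ⇐ endo cycloisomerisation of alkynol 5 ⇐ anti aldol of methyl acetate with (2S)-2-chloropent-4-ynal ⇐ organocatalytic α-chlorination of pent-4-ynal.

## Route

**Step 1**
Reactants: 1 pent-4-ynal
Product: 2 (2S)-2-chloropent-4-ynal
Conditions: N-chlorosuccinimide, (2R,5R)-2,5-diphenylpyrrolidine (10 mol %), CH2Cl2, 0 °C; used crude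
Reagents that add atoms: N-chlorosuccinimide, O=C1CCC(=O)N1Cl
Why: Enamine-catalysed α-chlorination of an aldehyde, in which the C2-symmetric amine shields one enamine face so that chlorine is delivered to give the 2S centre (the later ring C–Cl carbon).

**Step 2**
Reactants: 2 (2S)-2-chloropent-4-ynal; 3 methyl acetate
Product: 5 methyl (3R,4S)-4-chloro-3-hydroxyhept-6-ynoate, via lithium enolate of methyl acetate 4 (not isolated)
Conditions: LiN(iPr)2, THF, −78 °C; then 2, −78 °C, 15 min; AcOH quench at −78 °C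
Reagents that add atoms: none
Why: Aldol addition to an α-chloro aldehyde under Cornforth–Evans control, where the enolate attacks the conformer with C=O and C–Cl antiperiplanar to give the 3,4-anti chlorohydrin and hence the 3R carbinol.

**Step 3**
Reactants: 5 methyl (3R,4S)-4-chloro-3-hydroxyhept-6-ynoate
Product: 6 methyl 2-[(2R,3S)-3-chloro-3,4-dihydro-2H-pyran-2-yl]acetate
Conditions: W(CO)6 (25 mol %), DABCO, THF, hν (350 nm), 60 °C
Reagents that add atoms: none
Why: McDonald-type alkynol cycloisomerisation through a tungsten vinylidene, which the hydroxyl attacks at the terminal carbon to close the six-membered enol ether (endo mode) without touching either stereocentre.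

**Step 4 (key step)**
Reactants: 6 methyl 2-[(2R,3S)-3-chloro-3,4-dihydro-2H-pyran-2-yl]acetate; 7 3-bromoprop-1-ene (allyl bromide)
Product: 8 methyl 2-[(2R,3S,5S,6R)-5-bromo-3-chloro-6-(prop-2-en-1-yl)oxan-2-yl]acetate
Conditions: 7 (10 equiv), 2,2'-azobis(4-methoxy-2,4-dimethylvaleronitrile) (0.2 equiv, in portions), K2CO3, degassed benzene, 40 °C
Reagents that add atoms: none
Why: Proposed new method: a bromine atom (released when the initiator radical adds to allyl bromide) adds reversibly to C5 of the enol ether to give a bromine-bridged 2-oxanyl radical, which is trapped by allyl bromide through addition and β-scission of Br• (the chain carrier), so that Br and allyl are delivered trans-diaxially across the half-chair whose C2 and C3 substituents stay equatorial, setting C5 (S) and C6 (R) with the allyl group trans to both the bromine and the C2 side chain; the closest known reaction types are the bromine-radical-mediated bromoallylation of alkynes and allenes with allyl bromides and the axial selectivity of radical C-glycosylation.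

**Step 5**
Reactants: 9 2-bromobut-1-ene
Product: 10 2-(but-1-en-2-yl)-4,4,5,5-tetramethyl-1,3,2-dioxaborolane
Conditions: bis(pinacolato)diboron, PdCl2(PPh3)2 (3 mol %), PPh3, KOPh, toluene, 50 °C
Reagents that add atoms: bis(pinacolato)diboron, CC1(C)OB(OC1(C)C)B1OC(C)(C)C(C)(C)O1
Why: Miyaura borylation of an alkenyl bromide, which proceeds by oxidative addition, phenoxide-assisted transmetalation and reductive elimination and creates no stereocentre.

**Step 6**
Reactants: 8 methyl 2-[(2R,3S,5S,6R)-5-bromo-3-chloro-6-(prop-2-en-1-yl)oxan-2-yl]acetate; 10 2-(but-1-en-2-yl)-4,4,5,5-tetramethyl-1,3,2-dioxaborolane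
Product: 11 methyl 2-[(2R,3S,5S,6R)-5-bromo-3-chloro-6-[(2Z)-3-(4,4,5,5-tetramethyl-1,3,2-dioxaborolan-2-yl)pent-2-en-1-yl]oxan-2-yl]acetate
Conditions: 10 (3 equiv), second-generation Grubbs catalyst RuCl2(=CHPh)(H2IMes)(PCy3) (10 mol %), CH2Cl2, 40 °C
Reagents that add atoms: none
Why: Olefin cross-metathesis of a terminal alkene with a 1,1-disubstituted alkenyl boronate, which is expected to place the conjugating boronate trans to the ring CH2 and the ethyl group cis (the Z isomer), by analogy with the isopropenyl boronate case.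

**Step 7**
Reactants: 11 methyl 2-[(2R,3S,5S,6R)-5-bromo-3-chloro-6-[(2Z)-3-(4,4,5,5-tetramethyl-1,3,2-dioxaborolan-2-yl)pent-2-en-1-yl]oxan-2-yl]acetate
Product: 12 methyl 2-[(2R,3S,5S,6R)-5-bromo-6-[(2E)-3-bromopent-2-en-1-yl]-3-chlorooxan-2-yl]acetate
Conditions: CuBr2 (3 equiv), MeOH/H2O (1:1), 70 °C
Reagents that add atoms: copper dibromide, Br[Cu]Br
Why: Copper-mediated bromodeboronation, in which boron-to-copper transmetalation and C–Br reductive elimination occur with retention, so bromine takes the place of boron trans to the ring CH2 and gives the E vinyl bromide.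

**Step 8**
Reactants: 12 methyl 2-[(2R,3S,5S,6R)-5-bromo-6-[(2E)-3-bromopent-2-en-1-yl]-3-chlorooxan-2-yl]acetate
Product: 14 2-[(2R,3S,5S,6R)-5-bromo-6-[(2E)-3-bromopent-2-en-1-yl]-3-chlorooxan-2-yl]acetaldehyde, via aluminium hemiacetal 13 (not isolated)
Conditions: iBu2AlH (1.05 equiv), CH2Cl2, −78 °C; MeOH, then aq. KNaC4H4O6
Reagents that add atoms: none
Why: Partial reduction of an ester with iBu2AlH, where the tetrahedral aluminium hemiacetal (stabilised by the β ring oxygen) survives at −78 °C and releases the aldehyde only on work-up, with no stereocentre affected.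

**Step 9**
Reactants: 14 2-[(2R,3S,5S,6R)-5-bromo-6-[(2E)-3-bromopent-2-en-1-yl]-3-chlorooxan-2-yl]acetaldehyde
Product: 16 (2R,3S,5S,6R)-3-bromo-2-[(2E)-3-bromopent-2-en-1-yl]-5-chloro-6-[(2Z)-5-(triisopropylsilyl)pent-2-en-4-yn-1-yl]oxane, via lithium β-silyl alkoxide 15 (not isolated)
Conditions: 1,3-bis(triisopropylsilyl)propyne, nBuLi, THF, −78 °C; then 14, −78 to −20 °C
Reagents that add atoms: 1,3-bis(triisopropylsilyl)propyne, CC(C)[Si](C(C)C)(C(C)C)CC#C[Si](C(C)C)(C(C)C)C(C)C
Why: Peterson olefination with the lithiated bis-silyl propyne (Corey–Yamamoto enyne synthesis), in which the bulky silyl groups enforce the adduct that collapses by syn elimination of silanolate to the Z enyne.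

**Step 10**
Reactants: 16 (2R,3S,5S,6R)-3-bromo-2-[(2E)-3-bromopent-2-en-1-yl]-5-chloro-6-[(2Z)-5-(triisopropylsilyl)pent-2-en-4-yn-1-yl]oxane
Product: 17 (2R,3S,5S,6R)-3-bromo-2-[(2E)-3-bromopent-2-en-1-yl]-5-chloro-6-[(2Z)-pent-2-en-4-yn-1-yl]oxane (target)
Conditions: Bu4NF, THF, 0 °C
Reagents that add atoms: none
Why: Fluoride-induced protodesilylation of the alkynyl silane, which is fast at 0 °C and leaves the alkyl halides, both alkene geometries and all four stereocentres untouched.

## Compound list

1 | pent-4-ynal | C#CCCC=O | starting material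
2 | (2S)-2-chloropent-4-ynal | O=C[C@@H](Cl)CC#C | intermediate
3 | methyl acetate | COC(C)=O | starting material
4 | lithium enolate of methyl acetate (lithium 1-methoxyethen-1-olate) | [Li]OC(=C)OC | intermediate
5 | methyl (3R,4S)-4-chloro-3-hydroxyhept-6-ynoate | COC(=O)C[C@@H](O)[C@@H](Cl)CC#C | intermediate
6 | methyl 2-[(2R,3S)-3-chloro-3,4-dihydro-2H-pyran-2-yl]acetate | COC(=O)C[C@H]1OC=CC[C@@H]1Cl | intermediate
7 | 3-bromoprop-1-ene (allyl bromide) | C=CCBr | starting material
8 | methyl 2-[(2R,3S,5S,6R)-5-bromo-3-chloro-6-(prop-2-en-1-yl)oxan-2-yl]acetate | COC(=O)C[C@H]1O[C@H](CC=C)[C@@H](Br)C[C@@H]1Cl | intermediate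
9 | 2-bromobut-1-ene | C=C(Br)CC | starting material
10 | 2-(but-1-en-2-yl)-4,4,5,5-tetramethyl-1,3,2-dioxaborolane | C=C(CC)B1OC(C)(C)C(C)(C)O1 | intermediate
11 | methyl 2-[(2R,3S,5S,6R)-5-bromo-3-chloro-6-[(2Z)-3-(4,4,5,5-tetramethyl-1,3,2-dioxaborolan-2-yl)pent-2-en-1-yl]oxan-2-yl]acetate | COC(=O)C[C@H]1O[C@H](C/C=C(/B2OC(C)(C)C(C)(C)O2)CC)[C@@H](Br)C[C@@H]1Cl | intermediate
12 | methyl 2-[(2R,3S,5S,6R)-5-bromo-6-[(2E)-3-bromopent-2-en-1-yl]-3-chlorooxan-2-yl]acetate | COC(=O)C[C@H]1O[C@H](C/C=C(/Br)CC)[C@@H](Br)C[C@@H]1Cl | intermediate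
13 | diisobutylaluminium hemiacetal of 12 (new acetal carbon not defined) | COC(O[Al](CC(C)C)CC(C)C)C[C@H]1O[C@H](C/C=C(/Br)CC)[C@@H](Br)C[C@@H]1Cl | intermediate
14 | 2-[(2R,3S,5S,6R)-5-bromo-6-[(2E)-3-bromopent-2-en-1-yl]-3-chlorooxan-2-yl]acetaldehyde | O=CC[C@H]1O[C@H](C/C=C(/Br)CC)[C@@H](Br)C[C@@H]1Cl | intermediate
15 | lithium β-silyl alkoxide from addition of the lithiated bis-silyl propyne to 14 (two new centres not defined) | [Li]OC(C[C@H]1O[C@H](C/C=C(/Br)CC)[C@@H](Br)C[C@@H]1Cl)C(C#C[Si](C(C)C)(C(C)C)C(C)C)[Si](C(C)C)(C(C)C)C(C)C | intermediate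
16 | (2R,3S,5S,6R)-3-bromo-2-[(2E)-3-bromopent-2-en-1-yl]-5-chloro-6-[(2Z)-5-(triisopropylsilyl)pent-2-en-4-yn-1-yl]oxane | CC(C)[Si](C(C)C)(C(C)C)C#C/C=C\C[C@H]1O[C@H](C/C=C(/Br)CC)[C@@H](Br)C[C@@H]1Cl | intermediate
17 | (2R,3S,5S,6R)-3-bromo-2-[(2E)-3-bromopent-2-en-1-yl]-5-chloro-6-[(2Z)-pent-2-en-4-yn-1-yl]oxane | C#C/C=C\C[C@H]1O[C@H](C/C=C(/Br)CC)[C@@H](Br)C[C@@H]1Cl | target

## Step count and risks

Total steps: 10. Longest linear sequence: 9 (steps 1, 2, 3, 4, 6, 7, 8, 9, 10).

**Step 4 (bromine-atom bromoallylation of the enol ether).** The chain may be short, or traces of HBr may consume the enol ether. The fallback sets out from 6 and returns at 8. Compound 6 is treated with N-bromosuccinimide in methanol at −20 °C, which gives by trans-diaxial addition the bromo acetal methyl 2-[(2R,3S,5S,6S)-5-bromo-3-chloro-6-methoxyoxan-2-yl]acetate F1. F1 is then ionised with Me3SiOTf in CH2Cl2 at −78 °C in the presence of allyltrimethylsilane; the bromine-bridged oxocarbenium ion is attacked axially and anti to bromine, giving 8.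

**Step 6 (cross-metathesis with the 1,1-disubstituted boronate).** The ethyl-substituted partner is more hindered than the isopropenyl case and may couple slowly. The fallback sets out from 8 and returns at 11. The allyl group of 8 is ozonised (O3, CH2Cl2/MeOH, −78 °C; PPh3) to the aldehyde methyl 2-[(2R,3S,5S,6R)-5-bromo-3-chloro-6-(2-oxoethyl)oxan-2-yl]acetate F2. F2 is condensed at −78 °C in THF with the anion made from 1,1-bis(pinacolboryl)propane and lithium 2,2,6,6-tetramethylpiperidide; this boron–Wittig reaction gives the same Z alkenyl boronate 11.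

**Step 7 (bromodeboronation with retention).** The trisubstituted pinacol boronate may react slowly with CuBr2 or lose geometric purity. The fallback sets out from 11 and returns at 12. Compound 11 is converted with KHF2 in aqueous methanol into potassium trifluoro[(2Z)-1-[(2R,3S,5S,6R)-3-bromo-5-chloro-6-(2-methoxy-2-oxoethyl)oxan-2-yl]pent-2-en-3-yl]borate F3. F3 is brominated with Bu4NBr3 in THF/H2O at 0 °C, an ipso substitution that proceeds with retention and gives 12.

## Further compounds

F1 | step 4 | methyl 2-[(2R,3S,5S,6S)-5-bromo-3-chloro-6-methoxyoxan-2-yl]acetate | COC(=O)C[C@H]1O[C@H](OC)[C@@H](Br)C[C@@H]1Cl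
F2 | step 6 | methyl 2-[(2R,3S,5S,6R)-5-bromo-3-chloro-6-(2-oxoethyl)oxan-2-yl]acetate | COC(=O)C[C@H]1O[C@H](CC=O)[C@@H](Br)C[C@@H]1Cl
F3 | step 7 | potassium trifluoro[(2Z)-1-[(2R,3S,5S,6R)-3-bromo-5-chloro-6-(2-methoxy-2-oxoethyl)oxan-2-yl]pent-2-en-3-yl]borate | COC(=O)C[C@H]1O[C@H](C/C=C(/[B-](F)(F)F)CC)[C@@H](Br)C[C@@H]1Cl.[K+]
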